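**Retrosynthetic overview**
- Target ⇒ 3-hydroxy-7,8,3',4',5'-pentamethoxyflavone by disconnecting the C5–O bond; in the forward direction this is a late carbonyl-directed peri C–H oxygenation (the new step).
- That 5-deoxyflavonol ⇒ 2'-hydroxychalcone by disconnecting O1–C2 and C3–O (Algar–Flynn–Oyamada oxidative cyclisation).
- Chalcone ⇒ 2'-hydroxy-3',4'-dimethoxyacetophenone + 3,4,5-trimethoxybenzaldehyde (Claisen–Schmidt, the only C–C bond made).
- Ring order: rings A and B are bought; ring C (the pyranone) is closed in step 2; the 5-OH goes on last, so no protecting groups or O-demethylation are needed.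

Assumption: the target is a planar, achiral flavonol with no stereocentre, so "single enantiomer" needs no stereocontrol; compounds 1 and 2 are taken as catalogue chemicals.

**Route**

Step 1
Reactants: 1 2'-hydroxy-3',4'-dimethoxyacetophenone; 2 3,4,5-trimethoxybenzaldehyde
Product: 3 (E)-2'-hydroxy-3',4',3,4,5-pentamethoxychalcone
Conditions: KOH (50% aq, 5 equiv), EtOH, rt, 24 h; then 2 M HCl, 0 °C
Reagents that add atoms: none
Why: Claisen–Schmidt (crossed aldol) condensation of a methyl ketone with a non-enolisable aldehyde, where E1cB dehydration gives the conjugated (E)-enone and no stereocentre is formed.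

Step 2
Reactants: 3 (E)-2'-hydroxy-3',4',3,4,5-pentamethoxychalcone
Product: 5 3-hydroxy-7,8,3',4',5'-pentamethoxyflavone, via trans-dihydroflavonol 4 (not isolated)
Conditions: 30% aq H2O2 (5 equiv), 2 M NaOH (5 equiv), MeOH, 0 °C → rt, 4 h; then 2 M HCl
Reagents that add atoms: hydrogen peroxide, OO
Why: Algar–Flynn–Oyamada oxidative cyclisation, in which 6-endo attack of the 2'-phenoxide on the enone coupled with hydroperoxide oxygenation at Cα forms O1–C2 and C3–O; the racemic trans-dihydroflavonol 4 is dehydrogenated in the same alkaline peroxide so its two stereocentres are erased, and the absence of a 6'-substituent favours flavonol over aurone.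

Step 3
Reactants: 5 3-hydroxy-7,8,3',4',5'-pentamethoxyflavone
Product: 8 3,5-dihydroxy-7,8,3',4',5'-pentamethoxyflavone, via O3-trifluoroacetate 6 (not isolated), via bis-trifluoroacetate 7 (not isolated)
Conditions: TFA/TFAA (3:1), rt, 30 min; then [RuCl2(p-cymene)]2 (5 mol %), PhI(OCOCF3)2 (1.3 equiv, in portions), 60 °C, 6 h; work-up aq Na2S2O3 then THF/H2O, rt
Reagents that add atoms: [bis(trifluoroacetoxy)iodo]benzene, O=C(OI(OC(=O)C(F)(F)F)c1ccccc1)C(F)(F)F (one trifluoroacetate oxygen becomes the C5–O of 8); trifluoroacetic anhydride, O=C(OC(=O)C(F)(F)F)C(F)(F)F (CF3CO groups of 6 and 7 only, lost at work-up)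
Why: Proposed new method: a Ru(II)/Ru(IV) carbonyl-directed peri C–H oxygenation run on a free flavonol whose 3-OH is masked in the flask, which to my knowledge has not been shown; TFAA turns the O3/O4-chelating enol 5 into trifluoroacetate 6 so that C4=O acts as a monodentate weak donor to Ru(O2CCF3)2(p-cymene), carboxylate-assisted ruthenation occurs at C5–H (para to the 8-OMe and the only C–H that can close a five-membered O–Ru–C chelate), PhI(OCOCF3)2 oxidises the ruthenacycle to Ru(IV), C–O reductive elimination gives aryl trifluoroacetate 7, which is too electron-poor to be over-oxidised to the 5,8-quinone, and aqueous work-up after quenching the oxidant hydrolyses both esters to 8; the closest known reaction type is the Ru- or Pd-catalysed ketone-directed ortho C–H hydroxylation of aryl ketones and 3-unsubstituted chromones in TFA/TFAA; no stereocentre is formed.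

**Compound list**
1 | 2'-hydroxy-3',4'-dimethoxyacetophenone [1-(2-hydroxy-3,4-dimethoxyphenyl)ethan-1-one] | CC(=O)c1ccc(OC)c(OC)c1O | starting material
2 | 3,4,5-trimethoxybenzaldehyde | COc1cc(C=O)cc(OC)c1OC | starting material
3 | (E)-1-(2-hydroxy-3,4-dimethoxyphenyl)-3-(3,4,5-trimethoxyphenyl)prop-2-en-1-one | COc1cc(/C=C/C(=O)c2ccc(OC)c(OC)c2O)cc(OC)c1OC | intermediate
4 | rac-trans-3-hydroxy-7,8-dimethoxy-2-(3,4,5-trimethoxyphenyl)chroman-4-one (racemate; 2R,3R enantiomer drawn) | COc1cc([C@@H]2[C@H](C(=O)c3ccc(OC)c(OC)c3O2)O)cc(OC)c1OC | intermediate (not isolated)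
5 | 3-hydroxy-7,8-dimethoxy-2-(3,4,5-trimethoxyphenyl)-4H-chromen-4-one | COc1cc(-c2oc3c(OC)c(OC)ccc3c(=O)c2O)cc(OC)c1OC | intermediate
6 | 7,8-dimethoxy-4-oxo-2-(3,4,5-trimethoxyphenyl)-4H-chromen-3-yl trifluoroacetate | COc1cc(-c2oc3c(OC)c(OC)ccc3c(=O)c2OC(=O)C(F)(F)F)cc(OC)c1OC | intermediate (not isolated)
7 | 7,8-dimethoxy-4-oxo-2-(3,4,5-trimethoxyphenyl)-4H-chromene-3,5-diyl bis(trifluoroacetate) | COc1cc(-c2oc3c(OC)c(OC)cc(OC(=O)C(F)(F)F)c3c(=O)c2OC(=O)C(F)(F)F)cc(OC)c1OC | intermediate (not isolated)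
8 | 3,5-dihydroxy-7,8-dimethoxy-2-(3,4,5-trimethoxyphenyl)-4H-chromen-4-one (3,5-dihydroxy-7,8,3',4',5'-pentamethoxyflavone; achiral) | COc1cc(-c2oc3c(OC)c(OC)cc(O)c3c(=O)c2O)cc(OC)c1OC | target

**Step count and risks**

Total step count: 3. Longest linear sequence: 3 (steps 1 and 2 can be telescoped in one pot if desired).

The three steps most likely to fail, most risky first:

Step 3 (proposed new C5–H oxygenation). The risks are that PhI(OCOCF3)2 in TFA attacks the electron-rich methoxyaryl rings, that C4=O flanked by the acyloxy group binds Ru too weakly, and that unmasked 3-OH sequesters the catalyst. The fallback uses known chemistry only, sets out from aldehyde 2 and comes back at target 8. Aldehyde 2 is condensed (KOH, EtOH, rt) with purchased 2'-hydroxy-3',4',6'-trimethoxyacetophenone F1 (a catalogue compound, dearer than 1) to give (E)-2'-hydroxy-3',4',6',3,4,5-hexamethoxychalcone F2. Algar–Flynn–Oyamada oxidation (H2O2, NaOH, MeOH) then passes through racemic trans-3-hydroxy-5,7,8-trimethoxy-2-(3,4,5-trimethoxyphenyl)chroman-4-one F3 to 3-hydroxy-5,7,8,3',4',5'-hexamethoxyflavone F4; a modest yield is expected because the 6'-OMe favours some aurone. Finally BCl3 (CH2Cl2, −78 → 0 °C) cleaves only the 5-OMe peri to the carbonyl through the boron chelate, giving 8. These conditions are mild enough to avoid Wessely–Moser isomerisation.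

Step 2 (Algar–Flynn–Oyamada). The risks are aurone formation, stalling at the dihydroflavonol, and peroxide degradation of the electron-rich chalcone. The fallback sets out from chalcone 3 and comes back at flavonol 5. Chalcone 3 is cyclised and dehydrogenated with catalytic I2 in DMSO at 130 °C to 7,8,3',4',5'-pentamethoxyflavone F5. Dimethyldioxirane (acetone/CH2Cl2, 0 °C) epoxidises the C2=C3 bond to racemic 2,3-epoxy-7,8-dimethoxy-2-(3,4,5-trimethoxyphenyl)chroman-4-one F6. Catalytic TsOH then isomerises the epoxide to 5.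

Step 1 (Claisen–Schmidt). The risks are sluggish enolisation because the ketone is present as its phenoxide, Cannizzaro loss of 2, and partial closure to the flavanone. The fallback sets out from acetophenone 1 and comes back at chalcone 3. Acetophenone 1 is protected (NaH, MOMCl, DMF, 0 °C → rt) as 3',4'-dimethoxy-2'-(methoxymethoxy)acetophenone F7. This neutral ketone condenses with 2 (KOH, EtOH, rt) to (E)-2'-(methoxymethoxy)-3',4',3,4,5-pentamethoxychalcone F8. HCl in MeOH (3 M, 50 °C) removes the MOM group to give 3.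

**Further compounds**
F1 | step 3 | 2'-hydroxy-3',4',6'-trimethoxyacetophenone (purchased) | CC(=O)c1c(OC)cc(OC)c(OC)c1O
F2 | step 3 | (E)-1-(2-hydroxy-3,4,6-trimethoxyphenyl)-3-(3,4,5-trimethoxyphenyl)prop-2-en-1-one | COc1cc(/C=C/C(=O)c2c(OC)cc(OC)c(OC)c2O)cc(OC)c1OC
F3 | step 3 | rac-trans-3-hydroxy-5,7,8-trimethoxy-2-(3,4,5-trimethoxyphenyl)chroman-4-one (2R,3R enantiomer drawn; not isolated) | COc1cc([C@@H]2[C@H](C(=O)c3c(OC)cc(OC)c(OC)c3O2)O)cc(OC)c1OC
F4 | step 3 | 3-hydroxy-5,7,8-trimethoxy-2-(3,4,5-trimethoxyphenyl)-4H-chromen-4-one | COc1cc(-c2oc3c(OC)c(OC)cc(OC)c3c(=O)c2O)cc(OC)c1OC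
F5 | step 2 | 7,8-dimethoxy-2-(3,4,5-trimethoxyphenyl)-4H-chromen-4-one | COc1cc(-c2cc(=O)c3ccc(OC)c(OC)c3o2)cc(OC)c1OC
F6 | step 2 | rac-2,3-epoxy-7,8-dimethoxy-2-(3,4,5-trimethoxyphenyl)chroman-4-one (cis-fused; one enantiomer drawn) | COc1cc([C@]23O[C@H]2C(=O)c2ccc(OC)c(OC)c2O3)cc(OC)c1OC
F7 | step 1 | 1-[3,4-dimethoxy-2-(methoxymethoxy)phenyl]ethan-1-one | CC(=O)c1ccc(OC)c(OC)c1OCOC
F8 | step 1 | (E)-1-[3,4-dimethoxy-2-(methoxymethoxy)phenyl]-3-(3,4,5-trimethoxyphenyl)prop-2-en-1-one | COCOc1c(OC)c(OC)ccc1C(=O)/C=C/c1cc(OC)c(OC)c(OC)c1
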